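**Plan**

- Retrosynthesis: the two MOM ethers come off last; then the furan C2=C3 bond is cut, then the ester O1–C2 bond, giving a prenylated salicylaldehyde and a chromene-8-carboxylic acid.
- Enabling feature: C2=C3 joins C3 (on C3a) and C2 (between O1 and chromene C8). Both can be carried at carbonyl level: C3 as the formyl carbon of the salicylaldehyde, C2 as the carboxyl carbon of the acid esterified on O1.
- Further cuts: the aryl C5–prenyl bond (allyl–aryl cross-coupling) and the pyran O–CMe2 and C4–C4a bonds (propargyl ether, Claisen rearrangement).
- Forward order: prenyl onto the salicylaldehyde (steps 1–2); pyran ring onto the benzoate (steps 3–6); ester union (step 7); furan ring closed last on titanium (step 8); deprotection (step 9).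
- Stereochemistry: none to set; the target has no stereocentre and no configurationally defined alkene.

Key step: step 8

Remark: kanzonol V is achiral, so the "single enantiomer" is the compound itself and no asymmetric step is needed.

**Route**

Step 1
Reactants: 1 5-bromo-2,4-dihydroxybenzaldehyde
Product: 2 5-bromo-2-hydroxy-4-(methoxymethoxy)benzaldehyde
Conditions: MOMCl (1.05 equiv), K2CO3, acetone, 0 °C to rt
Reagents that add atoms: chloromethyl methyl ether, COCCl
Why: Williamson-type O-alkylation, selective for O4 because the 4-OH (para to the formyl group, ortho to Br) is the more acidic and free phenol while the 2-OH is held in a hydrogen bond to the aldehyde.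

Step 2
Reactants: 2 5-bromo-2-hydroxy-4-(methoxymethoxy)benzaldehyde; 3 prenylboronic acid pinacol ester
Product: 4 2-hydroxy-4-(methoxymethoxy)-5-(3-methylbut-2-en-1-yl)benzaldehyde
Conditions: Pd-PEPPSI-IPent (cat.), 5 M aq. KOH, THF, 70 °C
Reagents that add atoms: none
Why: Suzuki–Miyaura allyl–aryl coupling in which the bulky NHC–palladium catalyst should deliver the prenyl group through its unsubstituted α-carbon (linear isomer), while the MOM ether and the phenoxide-deactivated aldehyde tolerate aqueous hydroxide.

Step 3
Reactants: 5 methyl 2,4-dihydroxybenzoate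
Product: 6 methyl 2-hydroxy-4-(methoxymethoxy)benzoate
Conditions: MOMCl (1.05 equiv), K2CO3, acetone, rt
Reagents that add atoms: chloromethyl methyl ether, COCCl
Why: Williamson-type O-alkylation that should stop at O4, since the 2-OH is hydrogen-bonded to the ester carbonyl and does not react with a weak base at room temperature.

Step 4
Reactants: 6 methyl 2-hydroxy-4-(methoxymethoxy)benzoate; 7 3-chloro-3-methylbut-1-yne
Product: 8 methyl 4-(methoxymethoxy)-2-[(2-methylbut-3-yn-2-yl)oxy]benzoate
Conditions: DBU, CuCl2·2H2O (cat.), MeCN, 0 °C to rt
Reagents that add atoms: none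
Why: Copper-catalysed propargylic etherification in which the amidine base frees the hydrogen-bonded phenoxide, which captures the copper allenylidene at the tertiary carbon; O4 is blocked, so only the O2 ether can form.

Step 5
Reactants: 8 methyl 4-(methoxymethoxy)-2-[(2-methylbut-3-yn-2-yl)oxy]benzoate
Product: 10 methyl 5-(methoxymethoxy)-2,2-dimethyl-2H-chromene-8-carboxylate, via ortho-allenylphenol ester 9 (not isolated)
Conditions: N,N-diethylaniline, 190 °C
Reagents that add atoms: none
Why: Aryl propargyl ether Claisen rearrangement, whose [3,3] shift can reach only C3 (C1 carries the ester); the allenylphenol then undergoes a 1,5-hydrogen shift and oxa-6π electrocyclisation, placing the pyran oxygen ortho to the ester as the target requires.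

Step 6
Reactants: 10 methyl 5-(methoxymethoxy)-2,2-dimethyl-2H-chromene-8-carboxylate
Product: 11 5-(methoxymethoxy)-2,2-dimethyl-2H-chromene-8-carboxylic acid
Conditions: NaOH, MeOH/THF/H2O, 60 °C; then 1 M HCl to pH 4, 0 °C
Reagents that add atoms: sodium hydroxide, [Na+].[OH-]
Why: Ester saponification under conditions to which the MOM acetal and the chromene are inert, with cold acidification to pH 4 that should free the acid without cleaving the acetal.

Step 7
Reactants: 4 2-hydroxy-4-(methoxymethoxy)-5-(3-methylbut-2-en-1-yl)benzaldehyde; 11 5-(methoxymethoxy)-2,2-dimethyl-2H-chromene-8-carboxylic acid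
Product: 12 2-formyl-5-(methoxymethoxy)-4-(3-methylbut-2-en-1-yl)phenyl 5-(methoxymethoxy)-2,2-dimethyl-2H-chromene-8-carboxylate
Conditions: DCC, DMAP (cat.), CH2Cl2, 0 °C to rt
Reagents that add atoms: none
Why: Steglich esterification, in which DMAP passes the acyl group from the O-acylisourea to the only free phenol of 4 under neutral conditions that spare the aldehyde, both acetals and both alkenes.

Step 8
Reactants: 12 2-formyl-5-(methoxymethoxy)-4-(3-methylbut-2-en-1-yl)phenyl 5-(methoxymethoxy)-2,2-dimethyl-2H-chromene-8-carboxylate
Product: 13 6-(methoxymethoxy)-2-[5-(methoxymethoxy)-2,2-dimethyl-2H-chromen-8-yl]-5-(3-methylbut-2-en-1-yl)-1-benzofuran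
Conditions: TiCl3, Zn dust, THF, reflux, 2 h; then 12 in THF by syringe pump over 10 h (final ≤0.01 M), reflux; 10% aq. K2CO3 work-up
Reagents that add atoms: none
Why: Zinc-reduced titanium transfers an electron to the formyl group, the more easily reduced carbonyl, and the titanium-bound ketyl carbon (future C3) adds to the carbonyl carbon of the aryl ester held ortho to it (future C2); the titanium-bound 2,3-dioxygenated dihydrofuran so formed is deoxygenated on the oxophilic metal to the C2=C3 double bond, driven by Ti–O bond strength and furan aromaticity. The closest known reaction type is the McMurry-type intramolecular oxo-ester coupling that converts O-acylated salicyl aldehydes and ketones into benzofurans. The furan closes in 5-exo-trig fashion, C3 attacking C2 while the ester carbonyl oxygen stays outside the O1–C2–C3–C3a–C7a ring. No stereocentre is created. The step needs ring closure to win over bimolecular pinacol coupling and over reductive scission of the aryl ester or the allylic chromene ether; the ortho arrangement, slow addition to a large excess of reagent at high dilution, and the mild zinc couple rather than a Ti(0) reagent should secure this. The prenyl and chromene alkenes are not reduced, and partial loss of a MOM group to the Lewis-acidic titanium salts would be harmless because step 9 removes both.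

Step 9
Reactants: 13 6-(methoxymethoxy)-2-[5-(methoxymethoxy)-2,2-dimethyl-2H-chromen-8-yl]-5-(3-methylbut-2-en-1-yl)-1-benzofuran
Product: 14 kanzonol V
Conditions: 3 M aq. HCl, MeOH/THF, rt to 40 °C
Reagents that add atoms: none
Why: Acid-catalysed acetal exchange (MOM methanolysis) under dilute acid near room temperature, conditions under which cyclisation of the prenyl group onto the neighbouring phenol and addition to the chromene alkene, which need stronger acid or heat, should not compete.

**Compound list**

1 | 5-bromo-2,4-dihydroxybenzaldehyde | O=Cc1cc(Br)c(O)cc1O | starting material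
2 | 5-bromo-2-hydroxy-4-(methoxymethoxy)benzaldehyde | O=Cc1cc(Br)c(OCOC)cc1O | intermediate
3 | prenylboronic acid pinacol ester | CC(C)=CCB1OC(C)(C)C(C)(C)O1 | starting material
4 | 2-hydroxy-4-(methoxymethoxy)-5-(3-methylbut-2-en-1-yl)benzaldehyde | CC(C)=CCc1cc(C=O)c(O)cc1OCOC | intermediate
5 | methyl 2,4-dihydroxybenzoate | COC(=O)c1ccc(O)cc1O | starting material
6 | methyl 2-hydroxy-4-(methoxymethoxy)benzoate | COC(=O)c1ccc(OCOC)cc1O | intermediate
7 | 3-chloro-3-methylbut-1-yne | C#CC(C)(C)Cl | starting material
8 | methyl 4-(methoxymethoxy)-2-[(2-methylbut-3-yn-2-yl)oxy]benzoate | COC(=O)c1ccc(OCOC)cc1OC(C)(C)C#C | intermediate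
9 | methyl 2-hydroxy-4-(methoxymethoxy)-3-(3-methylbuta-1,2-dien-1-yl)benzoate (not isolated) | COC(=O)c1ccc(OCOC)c(C=C=C(C)C)c1O | intermediate
10 | methyl 5-(methoxymethoxy)-2,2-dimethyl-2H-chromene-8-carboxylate | COC(=O)c1ccc(OCOC)c2c1OC(C)(C)C=C2 | intermediate
11 | 5-(methoxymethoxy)-2,2-dimethyl-2H-chromene-8-carboxylic acid | OC(=O)c1ccc(OCOC)c2c1OC(C)(C)C=C2 | intermediate
12 | 2-formyl-5-(methoxymethoxy)-4-(3-methylbut-2-en-1-yl)phenyl 5-(methoxymethoxy)-2,2-dimethyl-2H-chromene-8-carboxylate | CC(C)=CCc1cc(C=O)c(OC(=O)c2ccc(OCOC)c3c2OC(C)(C)C=C3)cc1OCOC | intermediate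
13 | 6-(methoxymethoxy)-2-[5-(methoxymethoxy)-2,2-dimethyl-2H-chromen-8-yl]-5-(3-methylbut-2-en-1-yl)-1-benzofuran | CC(C)=CCc1cc2cc(-c3ccc(OCOC)c4c3OC(C)(C)C=C4)oc2cc1OCOC | intermediate
14 | kanzonol V | CC(C)=CCc1cc2cc(-c3ccc(O)c4c3OC(C)(C)C=C4)oc2cc1O | target

**Count and risks**

Total: 9 steps. Longest linear sequence: 7 steps (steps 3, 4, 5, 6, 7, 8, 9, from 5 to 14).

Step 8. Bimolecular pinacol coupling or simple reduction of the aldehyde, or reductive scission of the activated aryl ester or of the allylic chromene ether, may outrun the ring closure. The fallback forms the same C2=C3 bond with ylide polarity by an intramolecular Wittig reaction, setting out from 4 and 11. NaBH4 in MeOH should reduce 4 to 2-(hydroxymethyl)-5-(methoxymethoxy)-4-(3-methylbut-2-en-1-yl)phenol F1. Brief treatment with PPh3·HBr in MeCN should convert this salicyl alcohol into [2-hydroxy-4-(methoxymethoxy)-5-(3-methylbut-2-en-1-yl)benzyl]triphenylphosphonium bromide F2. Acid 11 is turned under neutral conditions, with 1-chloro-N,N,2-trimethylprop-1-en-1-amine in CH2Cl2, into 5-(methoxymethoxy)-2,2-dimethyl-2H-chromene-8-carbonyl chloride F3. Heating F2 and F3 with Et3N in toluene should bring about O-acylation, ylide formation and olefination of the ester carbonyl, which returns to the route at 13.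

Step 4. O-Alkylation of the hydrogen-bonded, ortho-flanked phenoxide may be slower than base-induced elimination and oligomerisation of the tertiary propargylic chloride. The fallback builds the pyran ring by a phenol–enal annulation instead of the ether/Claisen sequence, setting out from 6. Heating 6 with 3-methylbut-2-enal, phenylboronic acid and propionic acid in toluene, with azeotropic removal of water, should give ortho-specific condensation at C3 through the aryl boronate, then an o-quinone methide and oxa-6π electrocyclisation. This returns directly at 10, skipping 8 and 9, and makes no compound outside the list (F0).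

Step 2. Transfer of the allyl group through its γ-carbon (reverse-prenyl isomer), protodeboronation of the allylboronate, or sluggish oxidative addition to the phenoxide-rich aryl bromide may lower the outcome. The fallback separates carbon–carbon coupling from installation of the trisubstituted alkene, setting out from 2. Suzuki–Miyaura coupling with allylboronic acid pinacol ester (Pd(dppf)Cl2, aq. K2CO3, dioxane, 80 °C), where both allyl termini are identical, should give 2-hydroxy-4-(methoxymethoxy)-5-(prop-2-en-1-yl)benzaldehyde F4. Olefin cross-metathesis of F4 with excess 2-methylbut-2-ene (second-generation ruthenium benzylidene catalyst, CH2Cl2, 40 °C) should convert the allyl into the prenyl group, returning at 4.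

**Further compounds**

F1 | step 8 | 2-(hydroxymethyl)-5-(methoxymethoxy)-4-(3-methylbut-2-en-1-yl)phenol | CC(C)=CCc1cc(CO)c(O)cc1OCOC
F2 | step 8 | [2-hydroxy-4-(methoxymethoxy)-5-(3-methylbut-2-en-1-yl)benzyl]triphenylphosphonium bromide | CC(C)=CCc1cc(C[P+](c2ccccc2)(c2ccccc2)c2ccccc2)c(O)cc1OCOC.[Br-]
F3 | step 8 | 5-(methoxymethoxy)-2,2-dimethyl-2H-chromene-8-carbonyl chloride | O=C(Cl)c1ccc(OCOC)c2c1OC(C)(C)C=C2
F0 | step 4 | none | none
F4 | step 2 | 2-hydroxy-4-(methoxymethoxy)-5-(prop-2-en-1-yl)benzaldehyde | C=CCc1cc(C=O)c(O)cc1OCOC
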